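**Retrosynthetic overview**

1. The target is the cis-(6aR,11aR)-pterocarpan carrying a dimethylchromene (ring E) on ring A and an (R)-hydroxydimethylchroman (ring F) on ring D. The ring B ether O5–C6 is made last by Mitsunobu closure of the phenol–alcohol that hydride releases from the 6-oxo compound, and the ring F silyl ether is then cleaved.
2. Feature used: C11a bears O11 (ring C) and C6a bears C6 (ring B) on the same face, with an oxygen ortho on ring D (future O11) and on ring A (future O5). The C11a–O bond and C6 are therefore stored as a cis-β-lactone across C6a–C11a (C6 = lactone carbonyl, lactone oxygen on C11a). Its strain is spent to close ring C (O11 displaces at C11a with inversion) and then ring B (O5 is acylated by C6).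
3. Adjustment made: the phenols are unmasked in order, ring D (aryl TBS) first and ring A (aryl TIPS) only after C11a has lost its leaving group. A free ortho-phenoxide on ring A would eject the lactone carboxylate (o-quinone methide) and the acid would fragment with loss of CO2. Ring B is then closed with a carbodiimide, not strong acid, so the benzylic C11a–O11 bond is not ionised.
4. The cis-β-lactone comes from an Evans syn-aldol (C6a–C11a bond, both centres) between the ring D/F arylacetyl imide and the ring A/E salicylaldehyde, followed by LiOOH cleavage and sulfonyl chloride lactonisation.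
5. Both aryl halves come from one chromene aldehyde (2,4-dihydroxybenzaldehyde + 3-methylbut-2-enal); the ring F carbinol is set by Jacobsen epoxidation and hydrogenolysis. Ring order: pyran rings E and F → β-lactone → ring C → ring B (lactone) → ring B (ether).

Key step: step 14

Remark: pterocarpan locants (O5, C6, C6a, O11, C11a) and ring letters A–D are kept for ring-opened precursors as well; ring E is the 2,2-dimethylpyran on ring A, ring F the oxygenated 2,2-dimethyldihydropyran on ring D.

**Route**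

Step 1
Reactants: 1 2,4-dihydroxybenzaldehyde; 2 3-methylbut-2-enal
Product: 3 5-hydroxy-2,2-dimethyl-2H-chromene-6-carbaldehyde
Conditions: pyridine, 120 °C (sealed tube)
Reagents that add atoms: none
Why: Base-mediated chromenylation (aldol-type C-alkylation at C3, dehydration to the o-quinone methide, oxa-6π electrocyclisation) should give the angular chromene, because the 2-OH stays chelated to the formyl group and the 4-OH closes the pyran.

Step 2
Reactants: 3 5-hydroxy-2,2-dimethyl-2H-chromene-6-carbaldehyde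
Product: 4 2,2-dimethyl-5-(triisopropylsilyloxy)-2H-chromene-6-carbaldehyde
Conditions: i-Pr3SiOTf, 2,6-lutidine, CH2Cl2, 0 °C → rt
Reagents that add atoms: triisopropylsilyl trifluoromethanesulfonate, CC(C)[Si](OS(=O)(=O)C(F)(F)F)(C(C)C)C(C)C
Why: Silyl triflate silylation of the chelated, hindered phenol should install the slow-leaving aryl TIPS ether that has to outlast the ring D aryl TBS ether in step 14.

Step 3
Reactants: 3 5-hydroxy-2,2-dimethyl-2H-chromene-6-carbaldehyde
Product: 5 5-(tert-butyldimethylsilyloxy)-2,2-dimethyl-2H-chromene-6-carbaldehyde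
Conditions: t-BuMe2SiCl, imidazole, DMF, rt
Reagents that add atoms: tert-butyldimethylsilyl chloride, CC(C)(C)[Si](C)(C)Cl
Why: Imidazole-mediated silylation of the salicylaldehyde phenol should give the aryl TBS ether, the group that fluoride removes first in step 14.

Step 4
Reactants: 5 5-(tert-butyldimethylsilyloxy)-2,2-dimethyl-2H-chromene-6-carbaldehyde; 6 (methoxymethyl)triphenylphosphonium chloride
Product: 7 tert-butyl{[6-(2-methoxyvinyl)-2,2-dimethyl-2H-chromen-5-yl]oxy}dimethylsilane (E/Z mixture)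
Conditions: KOt-Bu, THF, 0 °C; then 5, 0 °C → rt
Reagents that add atoms: none
Why: Wittig methoxymethylenation of an aromatic aldehyde should add the one carbon that becomes C6; the alkene geometry is irrelevant because both isomers hydrolyse to the same aldehyde.

Step 5
Reactants: 7 tert-butyl{[6-(2-methoxyvinyl)-2,2-dimethyl-2H-chromen-5-yl]oxy}dimethylsilane
Product: 8 2-[5-(tert-butyldimethylsilyloxy)-2,2-dimethyl-2H-chromen-6-yl]acetaldehyde
Conditions: 2 M HCl, THF, 40 °C
Reagents that add atoms: water, O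
Why: Acid-catalysed enol ether hydrolysis should free the arylacetaldehyde, which is used crude, while the hindered aryl TBS ether and the dimethylchromene tolerate dilute aqueous acid.

Step 6
Reactants: 8 2-[5-(tert-butyldimethylsilyloxy)-2,2-dimethyl-2H-chromen-6-yl]acetaldehyde
Product: 9 2-[5-(tert-butyldimethylsilyloxy)-2,2-dimethyl-2H-chromen-6-yl]acetic acid
Conditions: NaClO2, NaH2PO4, 2-methylbut-2-ene, t-BuOH/H2O, 0 °C → rt
Reagents that add atoms: sodium chlorite, [Na+].[O-]Cl=O
Why: Pinnick oxidation should give the arylacetic acid, the alkene scavenger taking up the hypochlorous acid before it can reach the chromene double bond or the electron-rich ring.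

Step 7
Reactants: 9 2-[5-(tert-butyldimethylsilyloxy)-2,2-dimethyl-2H-chromen-6-yl]acetic acid; 10 (S)-4-benzyl-2-oxazolidinone
Product: 12 (S)-4-benzyl-3-{2-[5-(tert-butyldimethylsilyloxy)-2,2-dimethyl-2H-chromen-6-yl]acetyl}oxazolidin-2-one, via mixed pivalic anhydride 11 (not isolated)
Conditions: t-BuCOCl, Et3N, THF, −20 °C; then 10, LiCl, −20 °C → rt
Reagents that add atoms: none
Why: N-acylation through the mixed anhydride should occur at the arylacetyl carbonyl because the pivaloyl carbonyl is shielded by the tert-butyl group.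

Step 8
Reactants: 12 (S)-4-benzyl-3-{2-[5-(tert-butyldimethylsilyloxy)-2,2-dimethyl-2H-chromen-6-yl]acetyl}oxazolidin-2-one
Product: 13 (S)-4-benzyl-3-{2-[(3R,4R)-5-(tert-butyldimethylsilyloxy)-3,4-epoxy-2,2-dimethylchroman-6-yl]acetyl}oxazolidin-2-one
Conditions: (R,R)-[N,N'-bis(3,5-di-tert-butylsalicylidene)cyclohexane-1,2-diaminato]MnCl (5 mol %, trivalent manganese), 4-phenylpyridine N-oxide, NaOCl (aq., pH 11.3), CH2Cl2, 0 °C
Reagents that add atoms: sodium hypochlorite, [Na+].[O-]Cl
Why: Jacobsen–Katsuki epoxidation of a cis-disubstituted 2,2-dimethylchromene, the best substrate class for this catalyst, should give the (3R,4R)-epoxide with the (R,R)-ligand and so set the ring F carbinol centre; the acid-labile epoxide is carried on without chromatography.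

Step 9
Reactants: 13 (S)-4-benzyl-3-{2-[(3R,4R)-5-(tert-butyldimethylsilyloxy)-3,4-epoxy-2,2-dimethylchroman-6-yl]acetyl}oxazolidin-2-one
Product: 14 (S)-4-benzyl-3-{2-[(3R)-5-(tert-butyldimethylsilyloxy)-3-hydroxy-2,2-dimethylchroman-6-yl]acetyl}oxazolidin-2-one
Conditions: H2 (1 atm), 10% Pd/C, EtOAc, rt
Reagents that add atoms: none
Why: Catalytic hydrogenolysis should cleave only the benzylic C4–O bond of the epoxide and leave the C3–O bond and its configuration alone; the fragment holds no other alkene and the imide, the C-benzyl group and the silyl ether are inert.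

Step 10
Reactants: 14 (S)-4-benzyl-3-{2-[(3R)-5-(tert-butyldimethylsilyloxy)-3-hydroxy-2,2-dimethylchroman-6-yl]acetyl}oxazolidin-2-one
Product: 15 (S)-4-benzyl-3-{2-[(3R)-3,5-bis(tert-butyldimethylsilyloxy)-2,2-dimethylchroman-6-yl]acetyl}oxazolidin-2-one
Conditions: t-BuMe2SiOTf, 2,6-lutidine, CH2Cl2, −40 → 0 °C
Reagents that add atoms: tert-butyldimethylsilyl trifluoromethanesulfonate, CC(C)(C)[Si](C)(C)OS(=O)(=O)C(F)(F)F
Why: The silyl triflate should silylate the neopentyl-type secondary alcohol, and 2,6-lutidine is too weak a base to enolise the arylacetyl imide.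

Step 11
Reactants: 15 (S)-4-benzyl-3-{2-[(3R)-3,5-bis(tert-butyldimethylsilyloxy)-2,2-dimethylchroman-6-yl]acetyl}oxazolidin-2-one; 4 2,2-dimethyl-5-(triisopropylsilyloxy)-2H-chromene-6-carbaldehyde
Product: 18 (S)-4-benzyl-3-{(2S,3S)-2-[(3R)-3,5-bis(tert-butyldimethylsilyloxy)-2,2-dimethylchroman-6-yl]-3-[2,2-dimethyl-5-(triisopropylsilyloxy)-2H-chromen-6-yl]-3-hydroxypropanoyl}oxazolidin-2-one, via (Z)-dibutylboron enolate 16 (not isolated), via dibutylboron aldolate 17 (not isolated)
Conditions: n-Bu2BOTf, i-Pr2NEt, CH2Cl2, −78 → 0 °C; then 4, −78 → 0 °C; then pH 7 phosphate buffer, MeOH, 30% H2O2, 0 °C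
Reagents that add atoms: none
Why: Evans syn-aldol: the (Z)-boron enolate should react through a closed Zimmerman–Traxler transition state on the face away from the benzyl group of the dipole-opposed auxiliary, forming the C6a–C11a bond and setting C6a (2S) and the C11a carbinol (3S) syn.

Step 12
Reactants: 18 (S)-4-benzyl-3-{(2S,3S)-2-[(3R)-3,5-bis(tert-butyldimethylsilyloxy)-2,2-dimethylchroman-6-yl]-3-[2,2-dimethyl-5-(triisopropylsilyloxy)-2H-chromen-6-yl]-3-hydroxypropanoyl}oxazolidin-2-one
Product: 20 (2S,3S)-2-[(3R)-3,5-bis(tert-butyldimethylsilyloxy)-2,2-dimethylchroman-6-yl]-3-[2,2-dimethyl-5-(triisopropylsilyloxy)-2H-chromen-6-yl]-3-hydroxypropanoic acid, via peroxy acid 19 (not isolated)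
Conditions: LiOH, 30% H2O2, THF/H2O, 0 °C; then Na2SO3 (aq.); then 1 M HCl to pH 4, 0 °C
Reagents that add atoms: hydrogen peroxide (as lithium hydroperoxide), OO
Why: Hydroperoxide cleavage of the imide should occur at the exocyclic carbonyl even of this hindered acyl group, and the weakly basic nucleophile at 0 °C should spare C6a, the aldol linkage and the two hindered aryl silyl ethers; sulfite then reduces the peracid.

Step 13
Reactants: 20 (2S,3S)-2-[(3R)-3,5-bis(tert-butyldimethylsilyloxy)-2,2-dimethylchroman-6-yl]-3-[2,2-dimethyl-5-(triisopropylsilyloxy)-2H-chromen-6-yl]-3-hydroxypropanoic acid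
Product: 21 (3S,4S)-3-[(3R)-3,5-bis(tert-butyldimethylsilyloxy)-2,2-dimethylchroman-6-yl]-4-[2,2-dimethyl-5-(triisopropylsilyloxy)-2H-chromen-6-yl]oxetan-2-one (cis-β-lactone)
Conditions: PhSO2Cl, pyridine, −20 → 0 °C
Reagents that add atoms: none
Why: Carboxyl activation as the mixed carboxylic–sulfonic anhydride and 4-exo-trig attack of the β-hydroxyl (β-lactonisation of a β-hydroxy acid) should proceed with retention at both centres, so the syn acid gives the cis-lactone; it is worked up cold and used at once because donor-substituted 4-aryl-β-lactones lose CO2.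

Step 14
Reactants: 21 (3S,4S)-cis-3,4-diaryloxetan-2-one (ring A O-TIPS; ring D O-TBS; ring F O-TBS)
Product: 25 (6aS,11aR)-6-oxo-cis-pterocarpan (ring B as aryl lactone; rings A–F in place; ring F O-TBS), via ring D phenoxide lactone 22 (not isolated), via O-TIPS dihydrobenzofuran carboxylate 23 (not isolated), via phenol acid 24 (not isolated)
Conditions: n-Bu4NF (1.05 equiv), THF, −78 → −30 °C; then n-Bu4NF (1.5 equiv), 0 °C; then pyridinium chloride, EDC·HCl, 0 °C → rt
Reagents that add atoms: none
Why: Proposed new method: one equivalent of fluoride should cleave the ring D aryl TBS ether much faster than the ring A aryl TIPS ether or the ring F alkyl TBS ether, and the naked tetrabutylammonium phenoxide 22, held on C6a, should attack C11a anti to the lactone oxygen (SN2, alkyl–oxygen cleavage, ring C closed 5-exo-tet) with release of the four-ring strain and a carboxylate as leaving group; the closest known reactions are the alkyl–oxygen opening of β-lactones by phenoxide and carboxylate nucleophiles and the invertive intramolecular ring expansions of β-lactones to tetrahydrofurans. Inversion at C11a turns the cis-lactone into the cis-2-aryl-3-carboxylate 23, so the new C11a configuration (R) is dictated by C6a from the aldol and C6a itself is not touched. The step needs alkyl–oxygen in preference to acyl–oxygen attack (5-exo-trig addition at C6 would lead to a benzofuranone) and no enolisation at C6a; the benzylic C11a with its para-alkoxy and ortho-silyloxy donors, the soft phenoxide, the low temperature and the irreversible release of carboxylate should secure this. Ring A is unmasked only after C11a has lost its leaving group, because a free ortho-phenoxide there would expel the lactone carboxylate to an o-quinone methide that fragments with loss of CO2. The second charge of fluoride then frees the ring A phenol and, after buffering with pyridinium chloride, the carbodiimide closes ring B by 6-exo-trig acyl substitution (the lactonisation of a 3-(2-hydroxyaryl)propanoic acid), which only the cis acid 24 can undergo. Activation at C6 can epimerise C6a only towards a trans acid that cannot lactonise, so the cis-fused lactone 25 is the only outlet.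

Step 15
Reactants: 25 (6aS,11aR)-6-oxo-cis-pterocarpan (ring F O-TBS)
Product: 26 (6aR,11aR)-phenol–alcohol (ring B opened: ring A phenol and C6 primary alcohol; ring C intact; ring F O-TBS)
Conditions: LiAlH4, THF, −20 → 0 °C
Reagents that add atoms: none
Why: Hydride reduction of the aryl lactone should give the phenol and the primary alcohol without touching either stereocentre, the low temperature keeping the ring A phenoxide from opening ring C.

Step 16
Reactants: 26 (6aR,11aR)-phenol–alcohol
Product: 27 (6aR,11aR)-pterocarpan tert-butyldimethylsilyl ether (target with ring F O-TBS)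
Conditions: PPh3, DIAD, THF, 0 °C → rt
Reagents that add atoms: none
Why: Intramolecular Mitsunobu etherification (6-exo-tet attack of the ring A phenol on the activated primary C6 alcohol) should reclose ring B as the ether; no stereocentre is involved and the hindered silyl ether is inert.

Step 17
Reactants: 27 (6aR,11aR)-pterocarpan tert-butyldimethylsilyl ether
Product: 28 CNP0126417.1 (target)
Conditions: n-Bu4NF, THF, rt → 45 °C
Reagents that add atoms: none
Why: Fluoride cleavage of the hindered secondary silyl ether should free the (R)-carbinol of ring F, the pterocarpan and chromene units being inert to fluoride.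

**Compound list**

1 | 2,4-dihydroxybenzaldehyde | O=Cc1ccc(O)cc1O | starting material
2 | 3-methylbut-2-enal | CC(C)=CC=O | starting material
3 | 5-hydroxy-2,2-dimethyl-2H-chromene-6-carbaldehyde | CC1(C)C=Cc2c(O1)ccc(C=O)c2O | intermediate
4 | 2,2-dimethyl-5-(triisopropylsilyloxy)-2H-chromene-6-carbaldehyde | CC1(C)C=Cc2c(O1)ccc(C=O)c2O[Si](C(C)C)(C(C)C)C(C)C | intermediate
5 | 5-(tert-butyldimethylsilyloxy)-2,2-dimethyl-2H-chromene-6-carbaldehyde | CC1(C)C=Cc2c(O1)ccc(C=O)c2O[Si](C)(C)C(C)(C)C | intermediate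
6 | (methoxymethyl)triphenylphosphonium chloride | COC[P+](c1ccccc1)(c1ccccc1)c1ccccc1.[Cl-] | starting material
7 | tert-butyl{[6-(2-methoxyvinyl)-2,2-dimethyl-2H-chromen-5-yl]oxy}dimethylsilane (E/Z mixture) | CC1(C)C=Cc2c(O1)ccc(C=COC)c2O[Si](C)(C)C(C)(C)C | intermediate
8 | 2-[5-(tert-butyldimethylsilyloxy)-2,2-dimethyl-2H-chromen-6-yl]acetaldehyde | CC1(C)C=Cc2c(O1)ccc(CC=O)c2O[Si](C)(C)C(C)(C)C | intermediate
9 | 2-[5-(tert-butyldimethylsilyloxy)-2,2-dimethyl-2H-chromen-6-yl]acetic acid | CC1(C)C=Cc2c(O1)ccc(CC(=O)O)c2O[Si](C)(C)C(C)(C)C | intermediate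
10 | (S)-4-benzyl-2-oxazolidinone | O=C1OC[C@H](Cc2ccccc2)N1 | starting material
11 | mixed pivalic anhydride of 9 (not isolated) | CC1(C)C=Cc2c(O1)ccc(CC(=O)OC(=O)C(C)(C)C)c2O[Si](C)(C)C(C)(C)C | intermediate
12 | (S)-4-benzyl-3-{2-[5-(tert-butyldimethylsilyloxy)-2,2-dimethyl-2H-chromen-6-yl]acetyl}oxazolidin-2-one | O=C1OC[C@H](Cc2ccccc2)N1C(=O)Cc1ccc2OC(C)(C)C=Cc2c1O[Si](C)(C)C(C)(C)C | intermediate
13 | (3R,4R)-epoxide of 12 | O=C1OC[C@H](Cc2ccccc2)N1C(=O)Cc1ccc2c(c1O[Si](C)(C)C(C)(C)C)[C@H]1O[C@H]1C(C)(C)O2 | intermediate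
14 | (3R)-3-hydroxychroman imide | O=C1OC[C@H](Cc2ccccc2)N1C(=O)Cc1ccc2c(c1O[Si](C)(C)C(C)(C)C)C[C@@H](O)C(C)(C)O2 | intermediate
15 | (3R)-3,5-bis(silyloxy)chroman imide | O=C1OC[C@H](Cc2ccccc2)N1C(=O)Cc1ccc2c(c1O[Si](C)(C)C(C)(C)C)C[C@@H](O[Si](C)(C)C(C)(C)C)C(C)(C)O2 | intermediate
16 | (Z)-dibutylboron enolate of 15 (not isolated) | CCCCB(CCCC)O/C(=C\c1ccc2c(c1O[Si](C)(C)C(C)(C)C)C[C@@H](O[Si](C)(C)C(C)(C)C)C(C)(C)O2)N1C(=O)OC[C@@H]1Cc1ccccc1 | intermediate
17 | dibutylboron aldolate of 18 (not isolated) | O=C1OC[C@H](Cc2ccccc2)N1C(=O)[C@@H](c1ccc2c(c1O[Si](C)(C)C(C)(C)C)C[C@@H](O[Si](C)(C)C(C)(C)C)C(C)(C)O2)[C@H](OB(CCCC)CCCC)c1ccc2c(c1O[Si](C(C)C)(C(C)C)C(C)C)C=CC(C)(C)O2 | intermediate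
18 | (2S,3S)-syn-aldol imide | O=C1OC[C@H](Cc2ccccc2)N1C(=O)[C@@H](c1ccc2c(c1O[Si](C)(C)C(C)(C)C)C[C@@H](O[Si](C)(C)C(C)(C)C)C(C)(C)O2)[C@H](O)c1ccc2c(c1O[Si](C(C)C)(C(C)C)C(C)C)C=CC(C)(C)O2 | intermediate
19 | (2S,3S)-peroxy acid (not isolated) | OOC(=O)[C@@H](c1ccc2c(c1O[Si](C)(C)C(C)(C)C)C[C@@H](O[Si](C)(C)C(C)(C)C)C(C)(C)O2)[C@H](O)c1ccc2c(c1O[Si](C(C)C)(C(C)C)C(C)C)C=CC(C)(C)O2 | intermediate
20 | (2S,3S)-β-hydroxy acid | OC(=O)[C@@H](c1ccc2c(c1O[Si](C)(C)C(C)(C)C)C[C@@H](O[Si](C)(C)C(C)(C)C)C(C)(C)O2)[C@H](O)c1ccc2c(c1O[Si](C(C)C)(C(C)C)C(C)C)C=CC(C)(C)O2 | intermediate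
21 | (3S,4S)-cis-3,4-diaryloxetan-2-one (key-step precursor) | O=C1O[C@H](c2ccc3c(c2O[Si](C(C)C)(C(C)C)C(C)C)C=CC(C)(C)O3)[C@@H]1c1ccc2c(c1O[Si](C)(C)C(C)(C)C)C[C@@H](O[Si](C)(C)C(C)(C)C)C(C)(C)O2 | intermediate
22 | ring D phenoxide of the cis-lactone, tetrabutylammonium salt (not isolated) | O=C1O[C@H](c2ccc3c(c2O[Si](C(C)C)(C(C)C)C(C)C)C=CC(C)(C)O3)[C@@H]1c1ccc2c(c1[O-])C[C@@H](O[Si](C)(C)C(C)(C)C)C(C)(C)O2.CCCC[N+](CCCC)(CCCC)CCCC | intermediate
23 | (6aS,11aR)-cis-dihydrobenzofuran carboxylate with ring A O-TIPS, tetrabutylammonium salt (not isolated) | [O-]C(=O)[C@H]1c2ccc3c(c2O[C@H]1c1ccc2c(c1O[Si](C(C)C)(C(C)C)C(C)C)C=CC(C)(C)O2)C[C@@H](O[Si](C)(C)C(C)(C)C)C(C)(C)O3.CCCC[N+](CCCC)(CCCC)CCCC | intermediate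
24 | (6aS,11aR)-phenol acid (not isolated) | OC(=O)[C@H]1c2ccc3c(c2O[C@H]1c1ccc2c(c1O)C=CC(C)(C)O2)C[C@@H](O[Si](C)(C)C(C)(C)C)C(C)(C)O3 | intermediate
25 | (6aS,11aR)-6-oxo-cis-pterocarpan, ring F O-TBS (key-step product) | CC1(C)C=Cc2c(ccc3c2OC(=O)[C@H]2c4ccc5c(c4O[C@@H]32)C[C@@H](O[Si](C)(C)C(C)(C)C)C(C)(C)O5)O1 | intermediate
26 | (6aR,11aR)-phenol–alcohol, ring F O-TBS | OC[C@H]1c2ccc3c(c2O[C@H]1c1ccc2c(c1O)C=CC(C)(C)O2)C[C@@H](O[Si](C)(C)C(C)(C)C)C(C)(C)O3 | intermediate
27 | (6aR,11aR)-pterocarpan, ring F O-TBS | CC1(C)C=Cc2c(ccc3c2OC[C@H]2c4ccc5c(c4O[C@@H]32)C[C@@H](O[Si](C)(C)C(C)(C)C)C(C)(C)O5)O1 | intermediate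
28 | CNP0126417.1 | CC1(C)C=Cc2c(ccc3c2OC[C@H]2c4ccc5c(c4O[C@@H]32)C[C@@H](O)C(C)(C)O5)O1 | target

**Step count and risks**

Total steps: 17. Longest linear sequence: 16 (steps 1, 3–17; step 2 is the one-step branch to aldehyde 4).

Step 14 (key step). The ring D phenoxide may add to the lactone carbonyl in place of displacing at C11a, proton exchange at C6a may outrun ring closure, or early loss of the ring A silyl group may trigger fragmentation with loss of CO2. The fallback uses known reactions only, sets out from hydroxy acid 20 and avoids the β-lactone. Trimethylsilyldiazomethane (MeOH/toluene, 0 °C) should give the methyl ester F1. Buffered fluoride (n-Bu4NF/AcOH, THF, −20 °C) should free only the ring D phenol to give the phenol ester F2. An intramolecular Mitsunobu etherification at the benzylic carbinol C11a (PPh3, DIAD, THF, 0 °C), a known way to close 2-aryl-2,3-dihydrobenzofurans and pterocarpans with inversion, should give the cis-dihydrobenzofuran ester F3. LiAlH4 (THF, −20 °C) should reduce the ester to the primary alcohol F4, and n-Bu4NF at 0 °C should remove the ring A TIPS group to give phenol–alcohol 26, where the route is rejoined before step 16.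

Step 13. Heterolysis at the donor-substituted benzylic C11a during or after carboxyl activation may lead to decarboxylative elimination, or the benzylic hydroxyl may be sulfonylated in place of the carboxyl group. The fallback closes the four-membered ring from a thioester under neutral, thiophilic activation and sets out from aldol adduct 18, so it leaves out step 12 as well. LiSEt (EtSH, n-BuLi, THF, 0 °C) should exchange the auxiliary for the S-ethyl thioester F5. AgO2CCF3 with Na2HPO4 in MeCN at 0 °C should then let the β-hydroxyl displace the silver-bound thiolate with retention, returning to the route at lactone 21.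

Step 11. Addition of the boron enolate to the hindered, electron-rich ortho-silyloxy aldehyde may be sluggish, with reversal of the aldol or erosion of syn selectivity on warming. The fallback changes auxiliary and enolate type and sets out from imide 15. LiOOH cleavage should give the arylacetic acid F6, and EDC/DMAP coupling with (S)-4-benzyl-1,3-thiazolidine-2-thione should give the N-acyl thiazolidinethione F7. Its chlorotitanium enolate (TiCl4, i-Pr2NEt, N-methylpyrrolidinone, CH2Cl2, −78 → 0 °C), in which the metal also activates the aldehyde, should add to aldehyde 4 to give the syn-aldol thioimide F8 of the same (2S,3S) sense. Brief LiOH in aqueous THF at 0 °C should then release hydroxy acid 20, where the route is rejoined before step 13.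

Further compounds
F1 | step 14 | methyl (2S,3S)-ester of hydroxy acid 20 | COC(=O)[C@@H](c1ccc2c(c1O[Si](C)(C)C(C)(C)C)C[C@@H](O[Si](C)(C)C(C)(C)C)C(C)(C)O2)[C@H](O)c1ccc2c(c1O[Si](C(C)C)(C(C)C)C(C)C)C=CC(C)(C)O2
F2 | step 14 | methyl (2S,3S)-ester with free ring D phenol | COC(=O)[C@@H](c1ccc2c(c1O)C[C@@H](O[Si](C)(C)C(C)(C)C)C(C)(C)O2)[C@H](O)c1ccc2c(c1O[Si](C(C)C)(C(C)C)C(C)C)C=CC(C)(C)O2
F3 | step 14 | methyl (6aS,11aR)-cis-dihydrobenzofuran carboxylate with ring A O-TIPS | COC(=O)[C@H]1c2ccc3c(c2O[C@H]1c1ccc2c(c1O[Si](C(C)C)(C(C)C)C(C)C)C=CC(C)(C)O2)C[C@@H](O[Si](C)(C)C(C)(C)C)C(C)(C)O3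
F4 | step 14 | (6aR,11aR)-primary alcohol with ring A O-TIPS | OC[C@H]1c2ccc3c(c2O[C@H]1c1ccc2c(c1O[Si](C(C)C)(C(C)C)C(C)C)C=CC(C)(C)O2)C[C@@H](O[Si](C)(C)C(C)(C)C)C(C)(C)O3
F5 | step 13 | S-ethyl (2S,3S)-thioester of the syn-aldol | CCSC(=O)[C@@H](c1ccc2c(c1O[Si](C)(C)C(C)(C)C)C[C@@H](O[Si](C)(C)C(C)(C)C)C(C)(C)O2)[C@H](O)c1ccc2c(c1O[Si](C(C)C)(C(C)C)C(C)C)C=CC(C)(C)O2
F6 | step 11 | 2-[(3R)-3,5-bis(tert-butyldimethylsilyloxy)-2,2-dimethylchroman-6-yl]acetic acid | OC(=O)Cc1ccc2c(c1O[Si](C)(C)C(C)(C)C)C[C@@H](O[Si](C)(C)C(C)(C)C)C(C)(C)O2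
F7 | step 11 | (S)-4-benzyl-3-(arylacetyl)-1,3-thiazolidine-2-thione | S=C1SC[C@H](Cc2ccccc2)N1C(=O)Cc1ccc2c(c1O[Si](C)(C)C(C)(C)C)C[C@@H](O[Si](C)(C)C(C)(C)C)C(C)(C)O2
F8 | step 11 | (2S,3S)-syn-aldol thiazolidinethione imide | S=C1SC[C@H](Cc2ccccc2)N1C(=O)[C@@H](c1ccc2c(c1O[Si](C)(C)C(C)(C)C)C[C@@H](O[Si](C)(C)C(C)(C)C)C(C)(C)O2)[C@H](O)c1ccc2c(c1O[Si](C(C)C)(C(C)C)C(C)C)C=CC(C)(C)O2
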